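**Retrosynthetic overview**

1. The target is a tridepside with no stereocentre: ring A (4-hydroxy-2,3-dimethoxy-6-methylbenzoyl), ring B (middle 2-hydroxy-6-methylbenzoyl unit) and ring C (terminal 2-hydroxy-6-methylbenzoic acid). The last cuts are the two benzyl groups and the ester bond between the ring A carbonyl and O-4 of ring B.
2. Key cut: ring B and its ester bond to O-4 of ring C are made in one operation. The acylketene from diketo-dioxinone 5 is trapped by the 4-OH of benzyl orsellinate 7 (forming the ester C(=O)–O bond), and the open triketo chain is then folded by aldol condensation (forming the ring B bond between C1, which bears the carbonyl, and C6, which bears CH3).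
3. Diketo-dioxinone 5 comes from dioxinone 1 by two enolate acylations; ring C is bought as orsellinic acid 6 and only benzylated at its carboxyl group.
4. Ring A is not built: symmetric 5-methylpyrogallol is formylated, 4-O-benzylated, 2,3-di-O-methylated and oxidised to acid 16.
5. Order of ring formation: ring B is the only ring formed (step 4); rings A and C are aromatic from the start.

Key step: step 4

Assumption: 5-methylbenzene-1,2,3-triol, 2,4-dihydroxy-6-methylbenzoic acid and dioxinone 1 are taken as purchasable. A phenolic OH that is hydrogen bonded to an ortho ester carbonyl (the 2-OH of each orsellinate ring) is taken to be much less nucleophilic than a free 4-OH, as is usual in depside chemistry.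

**Route**

Step 1
Reactants: 1 2,2,6-trimethyl-4H-1,3-dioxin-4-one; 2 acetyl chloride
Product: 3 2,2-dimethyl-6-(2-oxopropyl)-4H-1,3-dioxin-4-one
Conditions: LiN(SiMe3)2 (2 equiv relative to 2), THF, −78 °C; then 2, −78 °C; aq. NH4Cl
Reagents that add atoms: none
Why: Kinetic deprotonation of the 6-methyl group gives the lithium dienolate, which should be C-acylated at its γ-carbon by acetyl chloride (vinylogous Claisen-type acylation), the second equivalent of base taking up the more acidic product.

Step 2
Reactants: 3 2,2-dimethyl-6-(2-oxopropyl)-4H-1,3-dioxin-4-one; 4 N-methoxy-N-methylacetamide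
Product: 5 6-(2,4-dioxopentyl)-2,2-dimethyl-4H-1,3-dioxin-4-one
Conditions: LiN(i-Pr)2 (2.2 equiv), THF, −78 °C; then 4, −78 to −40 °C; aq. HCl
Reagents that add atoms: none
Why: Double deprotonation gives a Weiler-type dianion whose terminal, more basic carbanion should be acylated by the Weinreb amide (Claisen-type acylation), the chelated tetrahedral adduct preventing over-addition until the quench.

Step 3
Reactants: 6 2,4-dihydroxy-6-methylbenzoic acid (orsellinic acid)
Product: 7 benzyl 2,4-dihydroxy-6-methylbenzoate (benzyl orsellinate)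
Conditions: BnBr (1.05 equiv), KHCO3 (1.2 equiv), DMF, 23 °C
Reagents that add atoms: benzyl bromide, BrCc1ccccc1
Why: Hydrogencarbonate should deprotonate only the carboxylic acid, so that SN2 O-alkylation of the carboxylate by benzyl bromide gives the benzyl ester and leaves both phenols free; the low temperature avoids decarboxylation of the acid.

Step 4
Reactants: 5 6-(2,4-dioxopentyl)-2,2-dimethyl-4H-1,3-dioxin-4-one; 7 benzyl 2,4-dihydroxy-6-methylbenzoate
Product: 11 benzyl 4-[(2,4-dihydroxy-6-methylbenzoyl)oxy]-2-hydroxy-6-methylbenzoate (benzyl lecanorate), via acylketene 8 (not isolated), via aryl triketo ester 9 (not isolated), via aldol adduct 10 (not isolated)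
Conditions: 5 added slowly to 7 (1.2 equiv), PhMe (concentrated), 110 °C; then Et3N (0.2 equiv), CH2Cl2, 0 to 23 °C; then HCl (4 M in dioxane), 23 °C
Reagents that add atoms: none
Why: Thermal retro-[4+2] loss of acetone from 5 gives acylketene 8, whose ketene carbon is attacked by the free 4-OH of 7 to give the aryl 3,5,7-trioxooctanoate 9, so the B–C depside bond is made without any activated benzoic acid. The catalytic amine then enolises C2 of 9, which adds to the C7 methyl ketone in a 6-(enolendo)-exo-trig aldol closure to give 10, and acid removes water to aromatise ring B with its 2-OH, 4-OH and 6-CH3 already in place. The closest known reaction type is the thermolysis of diketo-dioxinones in the presence of alcohols followed by aromatisation to resorcylate esters, together with the formation of aryl acetoacetates from dioxinones and phenols. No stereocentre survives, since the two centres of 10 are erased on dehydration. Site selectivity between the two hydroxyls of 7 rests on the 2-OH being held in a hydrogen bond to the benzyl ester carbonyl and flanked by it, and slow addition of 5 to concentrated phenol limits self-capture of the ketene by its own enol. Aldol closure is preferred over Claisen closure or lactonisation with loss of the phenol because the ketone is the more electrophilic carbonyl under a weak, non-nucleophilic amine in an aprotic medium, where no alkoxide is present to transesterify the aryl ester.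

Step 5
Reactants: 12 5-methylbenzene-1,2,3-triol
Product: 13 2,3,4-trihydroxy-6-methylbenzaldehyde
Conditions: HC(OEt)3, AlCl3, PhMe, 0 to 23 °C; then aq. HCl
Reagents that add atoms: triethyl orthoformate, CCOC(OCC)OCC; water, O
Why: Gross-type formylation by the dialkoxycarbenium ion from the orthoformate and AlCl3 should give one aldehyde after acetal hydrolysis, because the two free ring positions of the symmetric triol are equivalent, each ortho to one hydroxyl and para to another.

Step 6
Reactants: 13 2,3,4-trihydroxy-6-methylbenzaldehyde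
Product: 14 4-(benzyloxy)-2,3-dihydroxy-6-methylbenzaldehyde
Conditions: BnBr (1.0 equiv), NaHCO3, NaI (cat.), DMF, 40 °C, N2
Reagents that add atoms: benzyl bromide, BrCc1ccccc1
Why: Williamson etherification under weak base should take only the 4-OH, which is para to the formyl group and therefore the most acidic, and which is not tied up in the hydrogen bond that holds the 2-OH.

Step 7
Reactants: 14 4-(benzyloxy)-2,3-dihydroxy-6-methylbenzaldehyde
Product: 15 4-(benzyloxy)-2,3-dimethoxy-6-methylbenzaldehyde
Conditions: MeI (excess), K2CO3, DMF, 40 °C, N2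
Reagents that add atoms: iodomethane, CI
Why: Williamson O-methylation with carbonate in a dipolar aprotic solvent should alkylate both remaining phenols, the chelated 2-OH included.

Step 8
Reactants: 15 4-(benzyloxy)-2,3-dimethoxy-6-methylbenzaldehyde
Product: 16 4-(benzyloxy)-2,3-dimethoxy-6-methylbenzoic acid
Conditions: NaClO2, NaH2PO4, 2-methyl-2-butene (excess), t-BuOH/H2O, 23 °C
Reagents that add atoms: sodium chlorite, [Na+].[O-]Cl=O
Why: Pinnick oxidation should convert the hindered aldehyde to the acid while the alkene scavenger removes HOCl before it can chlorinate the electron-rich ring.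

Step 9
Reactants: 16 4-(benzyloxy)-2,3-dimethoxy-6-methylbenzoic acid; 11 benzyl 4-[(2,4-dihydroxy-6-methylbenzoyl)oxy]-2-hydroxy-6-methylbenzoate
Product: 17 benzyl 4-{[4-{[4-(benzyloxy)-2,3-dimethoxy-6-methylbenzoyl]oxy}-2-hydroxy-6-methylbenzoyl]oxy}-2-hydroxy-6-methylbenzoate
Conditions: (CF3CO)2O (excess), PhMe, 23 °C
Reagents that add atoms: none
Why: Depside esterification through the mixed trifluoroacetic anhydride suits 2,6-disubstituted benzoic acids (acylium-type activation), and only the 4-OH of ring B in 11 is free of a hydrogen bond to an ortho carbonyl, so it should be acylated in preference to the two chelated 2-OH groups.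

Step 10
Reactants: 17 benzyl 4-{[4-{[4-(benzyloxy)-2,3-dimethoxy-6-methylbenzoyl]oxy}-2-hydroxy-6-methylbenzoyl]oxy}-2-hydroxy-6-methylbenzoate
Product: 18 4-{[4-{[4-hydroxy-2,3-dimethoxy-6-methylbenzoyl]oxy}-2-hydroxy-6-methylbenzoyl]oxy}-2-hydroxy-6-methylbenzoic acid (target)
Conditions: H2 (1 atm), Pd/C (10%), EtOAc, 23 °C
Reagents that add atoms: none
Why: Catalytic hydrogenolysis should cleave the benzyl ether on ring A and the benzyl ester on ring C in one operation while the two aryl ester (depside) bonds stay intact.

**Compound list**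

1 | 2,2,6-trimethyl-4H-1,3-dioxin-4-one | CC1=CC(=O)OC(C)(C)O1 | starting material
2 | acetyl chloride | CC(Cl)=O | starting material
3 | 2,2-dimethyl-6-(2-oxopropyl)-4H-1,3-dioxin-4-one | CC(=O)CC1=CC(=O)OC(C)(C)O1 | intermediate
4 | N-methoxy-N-methylacetamide | CON(C)C(C)=O | starting material
5 | 6-(2,4-dioxopentyl)-2,2-dimethyl-4H-1,3-dioxin-4-one | CC(=O)CC(=O)CC1=CC(=O)OC(C)(C)O1 | intermediate
6 | 2,4-dihydroxy-6-methylbenzoic acid (orsellinic acid) | Cc1cc(O)cc(O)c1C(=O)O | starting material
7 | benzyl 2,4-dihydroxy-6-methylbenzoate (benzyl orsellinate) | Cc1cc(O)cc(O)c1C(=O)OCc1ccccc1 | intermediate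
8 | 3,5,7-trioxooct-1-en-1-one (acylketene) | CC(=O)CC(=O)CC(=O)C=C=O | intermediate (not isolated)
9 | benzyl 2-hydroxy-6-methyl-4-[(3,5,7-trioxooctanoyl)oxy]benzoate | CC(=O)CC(=O)CC(=O)CC(=O)Oc1cc(C)c(C(=O)OCc2ccccc2)c(O)c1 | intermediate (not isolated)
10 | benzyl 2-hydroxy-4-{[(2-hydroxy-2-methyl-4,6-dioxocyclohexyl)carbonyl]oxy}-6-methylbenzoate (mixture of stereoisomers, both centres lost on dehydration) | CC1(O)CC(=O)CC(=O)C1C(=O)Oc1cc(C)c(C(=O)OCc2ccccc2)c(O)c1 | intermediate (not isolated)
11 | benzyl 4-[(2,4-dihydroxy-6-methylbenzoyl)oxy]-2-hydroxy-6-methylbenzoate (benzyl lecanorate) | Cc1cc(O)cc(O)c1C(=O)Oc1cc(C)c(C(=O)OCc2ccccc2)c(O)c1 | intermediate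
12 | 5-methylbenzene-1,2,3-triol (5-methylpyrogallol) | Cc1cc(O)c(O)c(O)c1 | starting material
13 | 2,3,4-trihydroxy-6-methylbenzaldehyde | Cc1cc(O)c(O)c(O)c1C=O | intermediate
14 | 4-(benzyloxy)-2,3-dihydroxy-6-methylbenzaldehyde | Cc1cc(OCc2ccccc2)c(O)c(O)c1C=O | intermediate
15 | 4-(benzyloxy)-2,3-dimethoxy-6-methylbenzaldehyde | COc1c(OCc2ccccc2)cc(C)c(C=O)c1OC | intermediate
16 | 4-(benzyloxy)-2,3-dimethoxy-6-methylbenzoic acid | COc1c(OCc2ccccc2)cc(C)c(C(=O)O)c1OC | intermediate
17 | benzyl 4-{[4-{[4-(benzyloxy)-2,3-dimethoxy-6-methylbenzoyl]oxy}-2-hydroxy-6-methylbenzoyl]oxy}-2-hydroxy-6-methylbenzoate | COc1c(OCc2ccccc2)cc(C)c(C(=O)Oc2cc(C)c(C(=O)Oc3cc(C)c(C(=O)OCc4ccccc4)c(O)c3)c(O)c2)c1OC | intermediate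
18 | 4-{[4-{[4-hydroxy-2,3-dimethoxy-6-methylbenzoyl]oxy}-2-hydroxy-6-methylbenzoyl]oxy}-2-hydroxy-6-methylbenzoic acid | COc1c(O)cc(C)c(C(=O)Oc2cc(C)c(C(=O)Oc3cc(C)c(C(=O)O)c(O)c3)c(O)c2)c1OC | target

**Step count and risk**

Total step count: 10. Longest linear sequence: 6 steps (steps 5, 6, 7, 8, 9, 10; the dioxinone arm, steps 1, 2, 4, 9, 10, is 5 steps long).

Steps most likely to fail:

Step 4 (key step). Capture of the acylketene by a phenol is slower than by an alcohol, so the ketene may close on its own enol or dimerise before it is trapped. The aryl triketo ester may also partition towards Claisen closure or lactonisation with loss of the phenol instead of the aldol closure. The fallback builds the B–C ester by classical acylation with a preformed ring B. It sets out from 7 and comes back to the route at 11. Compound 7 is treated with allyl bromide (C=CCBr) and K2CO3 in DMF to give benzyl 2,4-bis(allyloxy)-6-methylbenzoate F1. KOH in aqueous DMSO at 90 °C followed by acidification gives 2,4-bis(allyloxy)-6-methylbenzoic acid F2. F2 is coupled with a second portion of 7 using (CF3CO)2O in toluene to give benzyl 4-{[2,4-bis(allyloxy)-6-methylbenzoyl]oxy}-2-hydroxy-6-methylbenzoate F3. Both allyl ethers are then removed with catalytic Pd(PPh3)4 and morpholine in THF to give 11.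

Step 9. Acylation may spread over the three phenolic hydroxyls of 11, the hindered acid 16 may be slow to form its acylium-type species, and the trifluoroacetic acid set free may scramble the B–C depside bond. The fallback changes the order of assembly so that each coupling meets only one non-chelated hydroxyl. It sets out from 16 and 7 and comes back to the route at 17. Acid 16 is coupled with purchased 2,4-dihydroxy-6-methylbenzaldehyde F4 using (CF3CO)2O in toluene to give 4-formyl-3-hydroxy-5-methylphenyl 4-(benzyloxy)-2,3-dimethoxy-6-methylbenzoate F5. Oxidation with NaClO2 and sulfamic acid in aqueous dioxane gives 4-{[4-(benzyloxy)-2,3-dimethoxy-6-methylbenzoyl]oxy}-2-hydroxy-6-methylbenzoic acid F6. F6 is then coupled with 7 using (CF3CO)2O in toluene to give 17.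

Step 2. Proton transfer from the enolisable acetyl donor to the strongly basic dianion, or acylation at oxygen or at the central carbon, may divert the terminal C-acylation. The fallback replaces the Claisen-type acylation by an aldol addition followed by oxidation. It sets out from 3 and comes back to the route at 5. The dianion of 3 (LiN(i-Pr)2, 2.2 equiv, THF, −78 °C) is added to acetaldehyde to give racemic 6-(4-hydroxy-2-oxopentyl)-2,2-dimethyl-4H-1,3-dioxin-4-one F7, which is oxidised with Dess–Martin periodinane in CH2Cl2 to give 5.

**Further compounds**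

F1 | step 4 | benzyl 2,4-bis(allyloxy)-6-methylbenzoate | C=CCOc1cc(C)c(C(=O)OCc2ccccc2)c(OCC=C)c1
F2 | step 4 | 2,4-bis(allyloxy)-6-methylbenzoic acid | C=CCOc1cc(C)c(C(=O)O)c(OCC=C)c1
F3 | step 4 | benzyl 4-{[2,4-bis(allyloxy)-6-methylbenzoyl]oxy}-2-hydroxy-6-methylbenzoate | C=CCOc1cc(C)c(C(=O)Oc2cc(C)c(C(=O)OCc3ccccc3)c(O)c2)c(OCC=C)c1
F4 | step 9 | 2,4-dihydroxy-6-methylbenzaldehyde (orsellinaldehyde, purchased building block) | Cc1cc(O)cc(O)c1C=O
F5 | step 9 | 4-formyl-3-hydroxy-5-methylphenyl 4-(benzyloxy)-2,3-dimethoxy-6-methylbenzoate | COc1c(OCc2ccccc2)cc(C)c(C(=O)Oc2cc(C)c(C=O)c(O)c2)c1OC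
F6 | step 9 | 4-{[4-(benzyloxy)-2,3-dimethoxy-6-methylbenzoyl]oxy}-2-hydroxy-6-methylbenzoic acid | COc1c(OCc2ccccc2)cc(C)c(C(=O)Oc2cc(C)c(C(=O)O)c(O)c2)c1OC
F7 | step 2 | 6-(4-hydroxy-2-oxopentyl)-2,2-dimethyl-4H-1,3-dioxin-4-one (racemic) | CC(O)CC(=O)CC1=CC(=O)OC(C)(C)O1
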